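The route cuts the biaryl bond between C3' of flavanone ring B (ortho to the 4'-oxygen) and C6 of flavone ring A (flanked by the 5- and 7-oxygens, the only position ortho to the chelated 5-hydroxyl). A Suzuki–Miyaura coupling forms this congested bond and, in one operation, unites two complete flavonoid units into the full C30 skeleton, leaving only hydrogenolysis. The precursors are a 6-iodoapigenin dibenzyl ether, whose iodine is steered to C6 by the free 5-hydroxyl, and an enantiopure (2S)-flavanone 3'-pinacolboronate, whose C2 is set beforehand by a palladium-catalysed asymmetric conjugate addition of an arylboronic acid to a chromone.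

Key step: step 6

Remark: the biaryl axis, flanked by only three small oxygen substituents, is treated as freely rotating, so C2 is the only stereogenic element to be controlled; boronic acid 6 is taken as a catalogue compound.

Step 1
Reactants: 1 apigenin (5,7-dihydroxy-2-(4-hydroxyphenyl)-4H-chromen-4-one)
Product: 2 7-(benzyloxy)-2-[4-(benzyloxy)phenyl]-5-hydroxy-4H-chromen-4-one
Conditions: BnBr (2.2 equiv), K2CO3, DMF, rt
Reagents that add atoms: benzyl bromide, BrCc1ccccc1
Why: Williamson etherification alkylates the acidic 7- and 4'-hydroxyls, whereas the 5-hydroxyl, hydrogen-bonded to the C4 carbonyl, should stay free at room temperature.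

Step 2
Reactants: 2 7-(benzyloxy)-2-[4-(benzyloxy)phenyl]-5-hydroxy-4H-chromen-4-one
Product: 3 7-(benzyloxy)-2-[4-(benzyloxy)phenyl]-5-hydroxy-6-iodo-4H-chromen-4-one
Conditions: benzyltrimethylammonium dichloroiodate (1.05 equiv), CaCO3, CH2Cl2/MeOH, rt
Reagents that add atoms: benzyltrimethylammonium dichloroiodate, C[N+](C)(C)Cc1ccccc1.Cl[I-]Cl
Why: Electrophilic aromatic iodination of a 5-hydroxy-7-alkoxyflavone is directed by the free chelated 5-hydroxyl to its ortho position C6 rather than C8, and CaCO3 takes up the HCl released.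

Step 3
Reactants: 4 5,7-dihydroxy-4H-chromen-4-one
Product: 5 5,7-bis(benzyloxy)-4H-chromen-4-one
Conditions: BnBr (2.6 equiv), K2CO3, DMF, 70 °C
Reagents that add atoms: benzyl bromide, BrCc1ccccc1
Why: Williamson etherification under forcing conditions alkylates both the 7-hydroxyl and the chelated 5-hydroxyl, and the chromone ring is stable to anhydrous carbonate.

Step 4
Reactants: 5 5,7-bis(benzyloxy)-4H-chromen-4-one; 6 [4-(benzyloxy)-3-bromophenyl]boronic acid
Product: 7 (2S)-5,7-bis(benzyloxy)-2-[4-(benzyloxy)-3-bromophenyl]-2,3-dihydro-4H-chromen-4-one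
Conditions: Pd(OCOCF3)2 (5 mol%), (R)-t-BuPyOx ((R)-4-tert-butyl-2-(pyridin-2-yl)-4,5-dihydrooxazole, 6 mol%), NH4PF6 (30 mol%), H2O (5 equiv), ClCH2CH2Cl, 60 °C
Reagents that add atoms: none
Why: Palladium-catalysed asymmetric conjugate addition of an arylboronic acid to a chromone, in which the aryl–palladium species (divalent palladium throughout, so the C–Br bond is untouched) carbometalates C2=C3 on the face left open by the tert-butyl group of the ligand and water protonates the enolate under base-free conditions that should not open the flavanone; by analogy with cyclic enones, where the (S)-ligand gives the (R)-β-aryl ketone, the (R)-ligand should deliver the (2S)-centre.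

Step 5
Reactants: 7 (2S)-5,7-bis(benzyloxy)-2-[4-(benzyloxy)-3-bromophenyl]-2,3-dihydro-4H-chromen-4-one
Product: 8 (2S)-5,7-bis(benzyloxy)-2-[4-(benzyloxy)-3-(4,4,5,5-tetramethyl-1,3,2-dioxaborolan-2-yl)phenyl]-2,3-dihydro-4H-chromen-4-one
Conditions: B2pin2 (1.3 equiv), KOAc, PdCl2(dppf) (dppf = 1,1'-bis(diphenylphosphino)ferrocene, 5 mol%), 1,4-dioxane, 80 °C
Reagents that add atoms: bis(pinacolato)diboron, CC1(C)OB(OC1(C)C)B1OC(C)(C)C(C)(C)O1
Why: Miyaura borylation (oxidative addition of zerovalent palladium to C3'–Br, acetate-assisted transmetalation with the diboron reagent, reductive elimination) uses only the weak base KOAc, which should not enolize the flavanone appreciably, so the (2S)-centre should be retained.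

Step 6
Reactants: 3 7-(benzyloxy)-2-[4-(benzyloxy)phenyl]-5-hydroxy-6-iodo-4H-chromen-4-one; 8 (2S)-5,7-bis(benzyloxy)-2-[4-(benzyloxy)-3-(4,4,5,5-tetramethyl-1,3,2-dioxaborolan-2-yl)phenyl]-2,3-dihydro-4H-chromen-4-one
Product: 9 7-(benzyloxy)-2-[4-(benzyloxy)phenyl]-6-{2-(benzyloxy)-5-[(2S)-5,7-bis(benzyloxy)-4-oxo-3,4-dihydro-2H-chromen-2-yl]phenyl}-5-hydroxy-4H-chromen-4-one
Conditions: Pd(OAc)2 (5 mol%), SPhos (2-dicyclohexylphosphino-2',6'-dimethoxybiphenyl, 10 mol%), K3PO4 (3.5 equiv), THF/H2O (10:1), 50 °C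
Reagents that add atoms: none
Why: Zerovalent palladium, formed from Pd(OAc)2 and SPhos, adds oxidatively to the C6–I bond of 3, the phosphate-activated boronate 8 transfers its ring B aryl group to palladium, and reductive elimination forms the C3'–C6 biaryl bond. This is a Suzuki–Miyaura coupling, the reaction type by which C–C-linked biflavones are classically assembled. No ring is closed and no stereocentre is created; the new axis carries three small oxygen substituents and is not expected to be configurationally stable. Site selectivity is fixed on both sides by the positions of iodine and boron, so the regiochemical questions (C6 versus C8 on flavone ring A, ring B versus ring A of the flavanone) are settled before the coupling. The step needs the 5-phenoxide of 3 to tolerate coupling and the (2S)-centre of 8 to survive base; the bulky electron-rich biarylphosphine should allow this tri-ortho-substituted coupling at 50 °C in a short time, which should keep retro-oxa-Michael opening of the non-phenolic flavanone slow.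

Step 7
Reactants: 9 7-(benzyloxy)-2-[4-(benzyloxy)phenyl]-6-{2-(benzyloxy)-5-[(2S)-5,7-bis(benzyloxy)-4-oxo-3,4-dihydro-2H-chromen-2-yl]phenyl}-5-hydroxy-4H-chromen-4-one
Product: 10 6-{5-[(2S)-5,7-dihydroxy-4-oxo-3,4-dihydro-2H-chromen-2-yl]-2-hydroxyphenyl}-5,7-dihydroxy-2-(4-hydroxyphenyl)-4H-chromen-4-one (CNP0277421.1)
Conditions: H2 (1 atm), Pd/C (10%), THF/MeOH, rt; neutral work-up
Reagents that add atoms: none
Why: Catalytic hydrogenolysis cleaves all five benzyl ethers under neutral conditions, which should leave the flavone C2=C3 bond, both carbonyl groups and the base-sensitive (2S)-centre untouched.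

Compound list
1 | apigenin (5,7-dihydroxy-2-(4-hydroxyphenyl)-4H-chromen-4-one) | O=c1cc(-c2ccc(O)cc2)oc2cc(O)cc(O)c12 | starting material
2 | 7-(benzyloxy)-2-[4-(benzyloxy)phenyl]-5-hydroxy-4H-chromen-4-one | O=c1cc(-c2ccc(OCc3ccccc3)cc2)oc2cc(OCc3ccccc3)cc(O)c12 | intermediate
3 | 7-(benzyloxy)-2-[4-(benzyloxy)phenyl]-5-hydroxy-6-iodo-4H-chromen-4-one | O=c1cc(-c2ccc(OCc3ccccc3)cc2)oc2cc(OCc3ccccc3)c(I)c(O)c12 | intermediate
4 | 5,7-dihydroxy-4H-chromen-4-one | O=c1ccoc2cc(O)cc(O)c12 | starting material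
5 | 5,7-bis(benzyloxy)-4H-chromen-4-one | O=c1ccoc2cc(OCc3ccccc3)cc(OCc3ccccc3)c12 | intermediate
6 | [4-(benzyloxy)-3-bromophenyl]boronic acid | OB(O)c1ccc(OCc2ccccc2)c(Br)c1 | starting material
7 | (2S)-5,7-bis(benzyloxy)-2-[4-(benzyloxy)-3-bromophenyl]-2,3-dihydro-4H-chromen-4-one | O=C1C[C@@H](c2ccc(OCc3ccccc3)c(Br)c2)Oc2cc(OCc3ccccc3)cc(OCc3ccccc3)c21 | intermediate
8 | (2S)-5,7-bis(benzyloxy)-2-[4-(benzyloxy)-3-(4,4,5,5-tetramethyl-1,3,2-dioxaborolan-2-yl)phenyl]-2,3-dihydro-4H-chromen-4-one | O=C1C[C@@H](c2ccc(OCc3ccccc3)c(B3OC(C)(C)C(C)(C)O3)c2)Oc2cc(OCc3ccccc3)cc(OCc3ccccc3)c21 | intermediate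
9 | 7-(benzyloxy)-2-[4-(benzyloxy)phenyl]-6-{2-(benzyloxy)-5-[(2S)-5,7-bis(benzyloxy)-4-oxo-3,4-dihydro-2H-chromen-2-yl]phenyl}-5-hydroxy-4H-chromen-4-one | O=C1C[C@@H](c2ccc(OCc3ccccc3)c(-c3c(OCc4ccccc4)cc4oc(-c5ccc(OCc6ccccc6)cc5)cc(=O)c4c3O)c2)Oc2cc(OCc3ccccc3)cc(OCc3ccccc3)c21 | intermediate
10 | 6-{5-[(2S)-5,7-dihydroxy-4-oxo-3,4-dihydro-2H-chromen-2-yl]-2-hydroxyphenyl}-5,7-dihydroxy-2-(4-hydroxyphenyl)-4H-chromen-4-one | O=C1C[C@@H](c2ccc(O)c(-c3c(O)cc4oc(-c5ccc(O)cc5)cc(=O)c4c3O)c2)Oc2cc(O)cc(O)c21 | target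

Total step count: 7. Longest linear sequence: 5 steps (4 to 5 to 7 to 8 to 9 to 10; steps 3, 4, 5, 6 and 7).

Steps most likely to fail

First, step 6 (the key coupling). Transmetalation and reductive elimination at the tri-ortho-substituted centre may be slow with the phenoxide-bearing iodide. Protodeiodination and protodeboronation may then compete, and a prolonged reaction may erode C2 through base-mediated ring opening and reclosure. Fallback: setting out from 3, the 5-hydroxyl is benzylated (BnBr, K2CO3, DMF, 60 °C) to give 5,7-bis(benzyloxy)-2-[4-(benzyloxy)phenyl]-6-iodo-4H-chromen-4-one F1. This neutral, more soluble iodide is coupled with 8 under heterogeneous, nearly anhydrous conditions (Pd(OAc)2, SPhos, finely ground K3PO4 with a few equivalents of water, toluene, 80 °C) to the fully benzylated biflavonoid (hexabenzyl ether of 10) F2. Hydrogenolysis of F2 (H2, Pd/C, THF/MeOH) returns to the route at 10.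

Second, step 4. Facial selectivity may be insufficient with the electron-rich para-alkoxyaryl group, and carbometalation of the electron-rich 5,7-dialkoxychromone may be slow while 6 is lost to protodeboronation. Fallback: setting out from 5 and 6, the achiral variant (Pd(OCOCF3)2, 2,2'-bipyridine, NH4PF6, H2O, ClCH2CH2Cl, 60 °C) gives racemic 5,7-bis(benzyloxy)-2-[4-(benzyloxy)-3-bromophenyl]-2,3-dihydro-4H-chromen-4-one F3. The racemate is resolved by preparative chromatography on a chiral stationary phase (amylose tris(3,5-dimethylphenylcarbamate)). The (2S)-enantiomer is 7, where the route is rejoined, and the (2R)-enantiomer F4 is set aside.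

Third, step 5. Heating with acetate may cause partial loss of configuration at C2 by reversible ring opening, and protodebromination may compete at the ortho-alkoxy-substituted carbon. Fallback: setting out from 7, base-free stannylation (Me3SnSnMe3, Pd(PPh3)4, toluene, 100 °C) gives (2S)-5,7-bis(benzyloxy)-2-[4-(benzyloxy)-3-(trimethylstannyl)phenyl]-2,3-dihydro-4H-chromen-4-one F5. This is joined to 3 by a copper-assisted Stille coupling (Pd2(dba)3, AsPh3, CuI, NMP, 60 °C), returning to the route at 9 without exposure of the flavanone to base.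

Further compounds
F1 | step 6 | 5,7-bis(benzyloxy)-2-[4-(benzyloxy)phenyl]-6-iodo-4H-chromen-4-one | O=c1cc(-c2ccc(OCc3ccccc3)cc2)oc2cc(OCc3ccccc3)c(I)c(OCc3ccccc3)c12
F2 | step 6 | 5,7-bis(benzyloxy)-2-[4-(benzyloxy)phenyl]-6-{2-(benzyloxy)-5-[(2S)-5,7-bis(benzyloxy)-4-oxo-3,4-dihydro-2H-chromen-2-yl]phenyl}-4H-chromen-4-one | O=C1C[C@@H](c2ccc(OCc3ccccc3)c(-c3c(OCc4ccccc4)cc4oc(-c5ccc(OCc6ccccc6)cc5)cc(=O)c4c3OCc3ccccc3)c2)Oc2cc(OCc3ccccc3)cc(OCc3ccccc3)c21
F3 | step 4 | racemic 5,7-bis(benzyloxy)-2-[4-(benzyloxy)-3-bromophenyl]-2,3-dihydro-4H-chromen-4-one | O=C1CC(c2ccc(OCc3ccccc3)c(Br)c2)Oc2cc(OCc3ccccc3)cc(OCc3ccccc3)c21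
F4 | step 4 | (2R)-5,7-bis(benzyloxy)-2-[4-(benzyloxy)-3-bromophenyl]-2,3-dihydro-4H-chromen-4-one | O=C1C[C@H](c2ccc(OCc3ccccc3)c(Br)c2)Oc2cc(OCc3ccccc3)cc(OCc3ccccc3)c21
F5 | step 5 | (2S)-5,7-bis(benzyloxy)-2-[4-(benzyloxy)-3-(trimethylstannyl)phenyl]-2,3-dihydro-4H-chromen-4-one | O=C1C[C@@H](c2ccc(OCc3ccccc3)c([Sn](C)(C)C)c2)Oc2cc(OCc3ccccc3)cc(OCc3ccccc3)c21
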